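Product in the larch run stops at 8.6 % while 60.6 % of the substrate still stands free, so a repeat is best followed by what stays behind and not by what is made.

| setting | alder | larch | elm | flask |
|---|---|---|---|---|
| substrate | 0.030 M (in portions, 3) | 0.030 M (in portions, 3) | 0.015 M (in portions, 3) | 0.030 M (in portions, 3) |
| partner | 0.016 M | 0.063 M | 0.0315 M | 0.0315 M |
| initiator | 1.5 mM | 1.5 mM | 1.5 mM | 1.5 mM |
| remark | run made earlier; portions every 2.5 min | run made earlier; portions every 2.5 min | run made earlier; portions every 2.5 min | the portions of substrate follow each other after 2.5 min, the first at the start |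
| time |  |  |  | 80 min |

| run | time / min | substrate / % | product / % |
|---|---|---|---|
| alder | 6.00 | 77.8 | 4.6 |
| alder | 10.0 | 68.6 | 4.0 |
| alder | 20.0 | 63.5 | 4.2 |
| alder | 30.0 | 63.3 | 4.2 |
| alder | 50.0 | 62.5 | 4.7 |
| alder | 80.0 | 62.8 | 4.5 |
| larch | 12.0 | 64.4 | 8.3 |
| larch | 25.0 | 60.9 | 8.7 |
| larch | 40.0 | 60.5 | 8.5 |
| larch | 50.0 | 60.4 | 8.7 |
| larch | 60.0 | 60.4 | 8.5 |
| larch | 80.0 | 60.6 | 8.6 |
| elm | 15.0 | 57.9 | 8.3 |
| elm | 30.0 | 55.5 | 8.3 |
| elm | 50.0 | 55.4 | 7.9 |
| elm | 60.0 | 55.0 | 8.1 |
| elm | 80.0 | 55.6 | 8.3 |

(each reading ± 0.3 percentage points)

- percent here means substrate units held: one ended chains A counts as two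
- the earlier runs were read with a standard deviation of 0.3 percentage points
- steps that have been proposed: substrate <-> dormant form; partner + chain carrier -> product + initiating radical; initiator -> 2 initiating radical; 2 chain carrier -> ended chains A; partner -> decomposed reagent; 2 initiating radical -> ended chains B; substrate + initiating radical <-> chain carrier
- what has gone from substrate into another species counts as reacted, even if it can come back
- the reaction counts as stopped when no species that holds the substrate changes by six tenths of a point or more over the second half of the time

1. why nothing more happens at 80 min, or that something still does (it is still moving / the partner has run out first / all of the substrate has reacted)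
2. conversion of substrate at 80 min
3. amount of product at 80 min, in percent of the substrate charged

The bench rule of the limiting reagent lets the smaller charge cap the product, one partner for one substrate. In the flask, partner over substrate is 1.05, so the rule puts the cap at the substrate charge. On the larch run, where that ratio is 2.10, the cap again stands at the substrate charge, yet the plateau product read there, 8.57 %, amounts to 4.08 % of the partner charged.

So the reckoning here works with what is left. With chain carrier assumed too small to count, free substrate S, dormant form D, product P and ended chains A, Z, add up to the charge. The plateaus give S = 60.5 % for larch, and S = 55.4 % with P = 8.15 % for elm. Their initiator is equal, so Z is taken as equal in moles, which is twice the points in elm. The two balances then give the free share φ = S/(S + D), read as 0.721. Thus on a plateau S is φ times what P and Z have not taken.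

Z comes to 7.50 % in larch and, in alder, left out of the solving, 8.14 %. The partner charge of the flask, 0.0315 M, lies near 0.0317 M, the geometric mean of the alder and larch charges, so the geometric mean of their plateaus is taken for the flask and gives P = 6.14 %, and the mean Z gives a conversion of 38.0 %.

The forecast says the partner has run out first, with conversion 38.4 % and product 6.4 %, both above this reckoning , and argues: “Of the offered options, only partner loss through decomposition fits”.

The answer of the flask is that the partner has run out first, with 0 % of the partner left, conversion 38.3 % and product 6.33 %.

    substrate ⇌ dormant form (K = 0.380, k = 0.00130 s⁻¹)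
    partner + chain carrier → product + initiating radical (k = 5100 M⁻¹ s⁻¹)
    initiator → 2 initiating radical (k = 0.00200 s⁻¹)
    2 chain carrier → ended chains A (k = 1.20 × 10⁷ M⁻¹ s⁻¹)
    partner → decomposed reagent (k = 0.0200 s⁻¹)
    2 initiating radical → ended chains B (k = 4.00 × 10⁶ M⁻¹ s⁻¹)
    substrate + initiating radical ⇌ chain carrier (K = 5.30 × 10⁶ M⁻¹, k = 3100 M⁻¹ s⁻¹)

In the flask, partner, whose half-life by decomposition alone is 0.58 min, stands at 0.144 % of its charge at 5.00 min, with product already at 6.32 %. With Z = 8.58 %, φ returns S = 61.3 % for the flask at 80.0 min, where the conversion leaves 61.7 %. The neighbouring flask, charged with 3.8 × 10⁻⁴ M of initiator, ends with product 3.45 % and Z = 2.22 %. For it φ returns S = 68.0 %, and its substrate stands at 68.4 %.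

The earlier runs and the new flask come from a simulation with constants of no real substance, and the scatter is random.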